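Precatalyst turns into free catalyst by a first-order step with a half-life of 0.853 h, so every flask opens with no free catalyst and gains it over the run.

common to all: second substrate 1.00 equiv; precatalyst 10 mol%; time 2.5 h

|  | starting material | reagent | remark |
|---|---|---|---|
| Thursday's | 33 mM (fed, over 2.0 h) | 2.50 equiv | all else is in the flask from the start; the feed brings no volume worth counting |
| Tuesday's | 33 mM | 2.50 equiv | everything together at the start |
| Wednesday's | 33 mM | 2.50 equiv (in portions, 3, over 2.0 h) | first portion at the start, last at 2.0 h |
| Monday's | 33 mM | 2.50 equiv (fed, over 2.0 h) | all else is in the flask from the start; the feed brings no volume worth counting |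

* which flask leads in share of target in target plus uncatalysed product ("all alike" within 1.5 percentage points) (Thursday's / Tuesday's / Wednesday's / Monday's / all alike)
* share of target in target plus uncatalysed product at the end, Thursday's
* share of target in target plus uncatalysed product at the end, Tuesday's
* share of target in target plus uncatalysed product at the end, Wednesday's
* share of target in target plus uncatalysed product at the end, Monday's

- a species is counted by the starting material in it: one homo dimer counts as two
- two of one species on the left: rate k times its square, two consumed each time
- run time (Thursday's): 2.5 h

    reagent + catalyst intermediate B → free catalyst + second product (k1 = 89.6 /M/h)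
    starting material + reagent → uncatalysed product (k2 = 4.84 /M/h)
    precatalyst → free catalyst (k3 = 0.813 /h)
    reagent + catalyst intermediate A → free catalyst + target (k4 = 811 /M/h)
    second substrate + free catalyst ⇌ catalyst intermediate B (K5 = 11.8 /M, k5 = 141 /M/h)
    2 starting material → homo dimer (k6 = 16.3 /M/h)
    starting material + free catalyst ⇌ catalyst intermediate A (K7 = 99.1 /M, k7 = 407 /M/h)

Starting material has two exits that count for the asked share. It meets free catalyst and becomes catalyst intermediate A, which reagent turns into target, or it meets reagent and becomes uncatalysed product. Each rate carries starting material, which cancels in their ratio. The exits are equal when free catalyst over reagent equals 4.84 /M/h over 407 /M/h: this is the break-even ratio 0.0119. Free catalyst over reagent, divided by the break-even ratio, is the lead, a selectivity factor, and lead over one plus lead is the share at that moment. Capture is counted as final here: with the whole reagent charge, intermediate A falls back at 4.11 /h and goes on at 66.9 /h.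

In Tuesday's flask, reagent stands at 82.5 mM from the start, so break-even needs 0.981 mM of free catalyst out of a charge of 3.30 mM. The release curve reaches that at 0.434 h. Thursday's flask crosses at the same time, but by then its feed has brought 21.7% of the starting material. Wednesday's first portion is a third of the reagent, so that flask crosses sooner, at 0.128 h. In Monday's flask, catalyst and reagent rise together, and the lead opens at 5.47. Even with the whole charge in at 2.0 h, the lead is 2.70, which gives moment shares from 84.5% down to 73.0% before any catalyst is held in intermediate B. The reckoned order is Monday's, Wednesday's, Thursday's, Tuesday's.

The forecast gives 71% for Monday's, 67% for Thursday's, 65% for Wednesday's and 51% for Tuesday's, and names Monday's as leader, on the ground that “Late feeding of starting material or keeping reagent low early both favour the catalytic route”. It differs from the reckoning by placing Thursday's above Wednesday's.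

The simulation gives 71.2% for Monday's, 67.7% for Wednesday's, 64.0% for Thursday's and 50.2% for Tuesday's. Monday's leads by 3.5 percentage points, which is more than the margin.

At the end of Monday's, free catalyst stands at 70.1% and reagent at 78.9% of their charges, a lead of 2.99 and a moment share of 74.9%. At 1.18 h in Monday's, intermediate A falls back at 0.12 of the rate at which it goes on. The neighbour of Monday's with 4.00 equiv of second substrate ends with free catalyst at 43.6% and reagent at 74.0%, a lead of 1.98 and a moment share of 66.4%. Its computed share is 61.1%, lower than Monday's.

(The constants were drawn at random within sensible limits, and the outcome is calculated.)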